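What does [target] at the end of the run do as the charge of substrate grows, and what end state must these flasks reach?

- [target] at the end for amber, teal, grey, violet, in this order
- the shape of the row from first to last (falls all the way / falls, then rises / hardly changes / rises, then falls / rises all the way)

the same everywhere: time 1.5 h
- amber: substrate 0.50 M
- teal: substrate 0.80 M
- grey: substrate 1.0 M
- violet: substrate 1.5 M

    substrate → target, rate k1*[substrate]/(1 + ([substrate]/sat1)) (sat1 = 0.19 M, k1 = 1.2 min⁻¹)
    2 substrate → homo dimer (k2 = 0.19 M⁻¹ min⁻¹)
    target → over-reaction product (k3 = 0.091 min⁻¹)
    target ⇌ isomer of the product (K4 = 22, k4 = 0.019 min⁻¹)

- percent here means substrate units held: one homo dimer counts as two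
- where a step has two of a species, its rate is k times that concentration squared, and two are used at each turn
- "hardly changes" means that all values lie within two and a half points (for a concentration: within two and a half percent of the largest)
- run time (amber): 1.5 h

We turn the question round and ask what a falling row needs. The ceiling of the passing of substrate into target, the rate constant times sat, gives a time scale of 6.58 min for the violet charge. The run is much longer, so we treat the making of target as an early burst. Target then drains by its two exits at 0.110 min⁻¹, a half-life of 6.30 min, much shorter than the run. The isomer of the product returns to target with a far smaller first-order constant, 8.64 × 10⁻⁴ min⁻¹.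

So late in the run target is in a quasi-steady state, with feed equal to drain. This gives [target]/[isomer of the product] = 0.00785, which we call the resting ratio: the back constant over the sum of the exits. It holds no concentration.

A falling row therefore needs [isomer of the product] to fall with the charge. By the forward constants, the isomer takes a share of 0.173 of the target made, the same in each flask, so the target made has to fall too. But a flask with a larger charge passes through the substrate concentrations of a flask with a smaller charge, and adds what it makes above them. The share of substrate going to target is still 0.191 at the violet start, and a falling row needs that share below zero. We commit to a rise all the way, less than in proportion to the charge.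

For amber the share at the start is 0.635. Averaging it with the share at vanishing substrate, we get 0.409 M of target made, and so 5.54 × 10⁻⁴ M at the end.

The forecast gives 5.600 × 10⁻⁴ M, 7.800 × 10⁻⁴ M, 8.900 × 10⁻⁴ M and 0.00107 M, shape rises all the way, a little above ours for amber. In its words, “the row stays tiny but still rises all the way”.

The simulation gives 5.64 × 10⁻⁴ M, 7.78 × 10⁻⁴ M, 8.82 × 10⁻⁴ M and 0.00106 M, shape rises all the way.

In the amber flask at 1.50 h, target stands at 0.113% of the charge and the isomer of the product at 13.6%, a ratio of 0.00831 against the resting ratio of 0.00785. In the violet flask the same ratio reads 0.00830 at 1.50 h, and at 15.0 h, with target at 0.0376% of the charge and the isomer of the product at 4.76%, it reads 0.00790.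

The rate constants belong to no real substance.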